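The decalin is cut at C1–C10 (eremophilane numbering: ring A = C1–C5 and C10, ring B = C5–C10). The key step exploits the 1,3-relationship of the C8 carbonyl and the ring-fusion carbon C10 in ring B: ring B is carried as a cyclohexane-1,3-dione vinylogous ester whose carbonyl carbon is the future C10. Its precursor bears, on the quaternary α'-carbon C5 (set by asymmetric enolate alkenylation), a 5-iodopentenyl chain; iodine–lithium exchange makes a C1 carbanion that adds to C10 and closes ring A, and acid transposes the carbonyl to C8 (Stork–Danheiser). From C5 alone, dissolving-metal reduction then sets C10, hydroboration C3 and C4, enolate hydroxylation C9.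

Key step: step 5

Remark: eremophilane numbering (C1–C15) is used for ring positions throughout; in step 3 the ligand antipode is taken that delivers the (R)-configured quaternary centre, the sense of induction being an assumption to be confirmed on the first run.

Step 1
Reactants: 1 3-ethoxycyclohex-2-en-1-one
Product: 2 3-ethoxy-6-methylcyclohex-2-en-1-one (racemic)
Conditions: LiN(i-Pr)2, THF, −78 °C; MeI, −78 → 0 °C
Reagents that add atoms: iodomethane, CI
Why: Kinetic α'-deprotonation of the vinylogous ester at the future C5 and SN2 methylation (Stork–Danheiser alkylation) should give 2, whose stereocenter is erased again on enolization in step 3.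

Step 2
Reactants: 3 5-chloropent-1-yne
Product: 4 2-bromo-5-chloropent-1-ene
Conditions: tetraethylammonium hydrogen dibromide (Et4N+ HBr2−), CH2Cl2, 40 °C
Reagents that add atoms: tetraethylammonium hydrogen dibromide, CC[N+](CC)(CC)CC.Br.[Br-]
Why: Markovnikov hydrobromination of the terminal alkyne by the hydrogen dibromide anion should stop at the 2-bromo-1-alkene (alkyne hydrohalogenation), the primary chloride being inert.

Step 3
Reactants: 2 3-ethoxy-6-methylcyclohex-2-en-1-one; 4 2-bromo-5-chloropent-1-ene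
Product: 5 (6R)-6-(5-chloropent-1-en-2-yl)-3-ethoxy-6-methylcyclohex-2-en-1-one
Conditions: LiN(SiMe3)2, THF, −78 °C; then 4, Pd2(dba)3 (2.5 mol %), enantiopure 2-(dicyclohexylphosphino)-2'-(dimethylamino)-1,1'-binaphthyl (6 mol %), toluene, 25 → 45 °C
Reagents that add atoms: none
Why: Palladium-catalysed asymmetric α-alkenylation of the preformed α'-enolate (enolate cross-coupling: oxidative addition of zerovalent palladium into the C(sp2)–Br bond, transmetalation, reductive elimination) should forge C5–C4 and set the quaternary C5 under control of the chiral monophosphine, the alkyl chloride not undergoing oxidative addition.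

Step 4
Reactants: 5 (6R)-6-(5-chloropent-1-en-2-yl)-3-ethoxy-6-methylcyclohex-2-en-1-one
Product: 6 (6R)-3-ethoxy-6-(5-iodopent-1-en-2-yl)-6-methylcyclohex-2-en-1-one
Conditions: NaI, acetone, 56 °C
Reagents that add atoms: sodium iodide, [Na+].[I-]
Why: Finkelstein halide exchange (SN2 at the primary carbon, driven by precipitation of NaCl) should give the iodide needed for fast halogen–lithium exchange.

Step 5
Reactants: 6 (6R)-3-ethoxy-6-(5-iodopent-1-en-2-yl)-6-methylcyclohex-2-en-1-one
Product: 8 (4aR)-4a-methyl-5-methylidene-4,4a,5,6,7,8-hexahydronaphthalen-2(3H)-one, via tertiary carbinol 7 (not isolated)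
Conditions: t-BuLi (2.1 equiv), Et2O–pentane, −78 → 0 °C; then 2 M HCl, THF, 23 °C
Reagents that add atoms: water, O
Why: Iodine–lithium exchange at the primary C1–I bond should be faster than any reaction of t-BuLi with the hindered, electron-rich vinylogous ester, and the resulting C1 alkyllithium adds to the C10 carbonyl (anionic cyclization; closest known type: halogen–metal-exchange-initiated cyclization of iodo ketones combined with the Stork–Danheiser 1,2-addition and transposition). Ring A is closed in the 6-exo-trig mode, carbanion onto C=O, to give carbinol 7. Aqueous acid hydrolyses the enol ether and eliminates the tertiary C10 hydroxyl, so the carbonyl moves to C8 and the C9=C10 enone 8 results. No stereocenter is created that persists: C10 ends sp2 and the C5 configuration from step 3 is carried through unchanged, which is why the ring-fusion geometry can be set later by reduction. The step needs exchange before carbonyl attack or γ-deprotonation and 1,2- rather than 1,4-addition; the iodide, the low temperature, the six-membered transition state and the alkoxy group on C8 (which deactivates the 1,4-site, itself out of reach of the chain) should secure this.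

Step 6
Reactants: 8 (4aR)-4a-methyl-5-methylidene-4,4a,5,6,7,8-hexahydronaphthalen-2(3H)-one
Product: 9 (4aR)-4a,5-dimethyl-4,4a,7,8-tetrahydronaphthalen-2(3H)-one
Conditions: RhCl3·3H2O (5 mol %), EtOH, 75 °C
Reagents that add atoms: none
Why: Metal-hydride-mediated alkene isomerization should move the exocyclic C4 methylene into ring A as the more stable trisubstituted C3=C4 alkene, the only endocyclic position open because C5 is quaternary.

Step 7
Reactants: 9 (4aR)-4a,5-dimethyl-4,4a,7,8-tetrahydronaphthalen-2(3H)-one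
Product: 10 (4aS,8aS)-4a,5-dimethyl-3,4,4a,7,8,8a-hexahydronaphthalen-2(1H)-one
Conditions: Li, NH3(l)–THF, t-BuOH (1 equiv), −78 °C; then isoprene, NH4Cl
Reagents that add atoms: none
Why: Dissolving-metal (Birch-type) reduction of the enone should protonate the β-carbanion at C10 axially, anti to the angular C5 methyl, giving the trans ring fusion, while the isolated C3=C4 alkene is not reduced.

Step 8
Reactants: 10 (4aS,8aS)-4a,5-dimethyl-3,4,4a,7,8,8a-hexahydronaphthalen-2(1H)-one
Product: 11 (4a'S,8a'S)-4a',5'-dimethyl-3',4',4a',7',8',8a'-hexahydro-1'H-spiro[1,3-dioxolane-2,2'-naphthalene]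
Conditions: HOCH2CH2OH, p-TsOH (cat.), benzene, reflux (Dean–Stark)
Reagents that add atoms: ethane-1,2-diol, OCCO
Why: Acid-catalysed ketalization with azeotropic removal of water should mask the C8 ketone against borane.

Step 9
Reactants: 11 (4a'S,8a'S)-4a',5'-dimethyl-3',4',4a',7',8',8a'-hexahydro-1'H-spiro[1,3-dioxolane-2,2'-naphthalene]
Product: 13 (4aS,5R,6R,8aS)-6-hydroxy-4a,5-dimethyloctahydronaphthalen-2(1H)-one, via hydroxy ketal 12 (not isolated)
Conditions: BH3·THF, THF, 0 → 23 °C; NaOH, H2O2; then 2 M HCl, THF, 23 °C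
Reagents that add atoms: hydrogen peroxide, OO
Why: Hydroboration–oxidation should add H and B syn across C3=C4 from the face opposite the adjacent axial C5 methyl with boron on the less substituted C3, so that oxidation with retention sets the equatorial 3-OH and the equatorial 4-methyl in one event, and acid then removes the dioxolane.

Step 10
Reactants: 13 (4aS,5R,6R,8aS)-6-hydroxy-4a,5-dimethyloctahydronaphthalen-2(1H)-one
Product: 14 (4aS,5R,6R,8aS)-6-hydroxy-3-(2-hydroxypropan-2-yl)-4a,5-dimethyloctahydronaphthalen-2(1H)-one (epimers at the new C7 centre)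
Conditions: LiN(i-Pr)2 (2.2 equiv), THF, −78 °C; ZnCl2; acetone, −78 → −40 °C
Reagents that add atoms: acetone, CC(C)=O
Why: Double deprotonation should give the C3 alkoxide and the kinetic C7 enolate (a trans-fused 2-decalone-type ketone enolizes away from the ring fusion), whose zinc enolate undergoes aldol addition to acetone.

Step 11
Reactants: 14 (4aS,5R,6R,8aS)-6-hydroxy-3-(2-hydroxypropan-2-yl)-4a,5-dimethyloctahydronaphthalen-2(1H)-one
Product: 15 (4aS,5R,6R,8aS)-6-hydroxy-4a,5-dimethyl-3-(propan-2-ylidene)octahydronaphthalen-2(1H)-one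
Conditions: p-TsOH·H2O (10 mol %), benzene, 70 °C
Reagents that add atoms: none
Why: Acid-catalysed dehydration of the tertiary β-hydroxy ketone (completion of the aldol condensation) should give the conjugated tetrasubstituted C7=C11 enone, the secondary C3 alcohol being stable under these conditions.

Step 12
Reactants: 16 3-methylfuran-2(5H)-one; 17 angelic acid, (2Z)-2-methylbut-2-enoic acid
Product: 20 (2Z)-2-methyl-4-{[(2Z)-2-methylbut-2-enoyl]oxy}but-2-enoic acid, via sodium hydroxy carboxylate 18 (not isolated), via angelic anhydride 19 (not isolated)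
Conditions: 16, NaOH (1.0 equiv), H2O–MeOH, 23 °C, evaporation to dryness; LiN(SiMe3)2, THF–DMF, −20 °C; 19 [from 17 (2.2 equiv), DCC, CH2Cl2, 0 °C, filtered], −20 → 0 °C; 1 M HCl
Reagents that add atoms: sodium hydroxide, [Na+].[OH-]
Why: Saponification of the butenolide fixes the Z geometry, the alkoxide–carboxylate cannot relactonize, and acyl transfer from angelic anhydride to the alkoxide (alkoxide acylation) should give the diester acid without angelate-to-tiglate isomerization.

Step 13
Reactants: 15 (4aS,5R,6R,8aS)-6-hydroxy-4a,5-dimethyl-3-(propan-2-ylidene)octahydronaphthalen-2(1H)-one; 20 (2Z)-2-methyl-4-{[(2Z)-2-methylbut-2-enoyl]oxy}but-2-enoic acid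
Product: 22 (1R,2R,4aS,8aS)-1,8a-dimethyl-6-oxo-7-(propan-2-ylidene)decahydronaphthalen-2-yl (2Z)-2-methyl-4-{[(2Z)-2-methylbut-2-enoyl]oxy}but-2-enoate, via mixed anhydride 21 (not isolated)
Conditions: 20, 2,4,6-Cl3C6H2COCl, Et3N, toluene, 23 °C; then 15, toluene, 80 °C
Reagents that add atoms: none
Why: Yamaguchi esterification through the mixed anhydride, run without a nucleophilic catalyst so that the Z-enoate does not isomerize, should acylate C3-OH, the only hydroxyl present.

Step 14
Reactants: 22 (1R,2R,4aS,8aS)-1,8a-dimethyl-6-oxo-7-(propan-2-ylidene)decahydronaphthalen-2-yl (2Z)-2-methyl-4-{[(2Z)-2-methylbut-2-enoyl]oxy}but-2-enoate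
Product: 23 (1R,2R,4aR,5S,8aR)-5-hydroxy-1,8a-dimethyl-6-oxo-7-(propan-2-ylidene)decahydronaphthalen-2-yl (2Z)-2-methyl-4-{[(2Z)-2-methylbut-2-enoyl]oxy}but-2-enoate (CNP0308665.1)
Conditions: KN(SiMe3)2 (1.05 equiv), THF, −78 °C; 2-(phenylsulfonyl)-3-phenyloxaziridine, −78 °C; NH4Cl
Reagents that add atoms: 2-(phenylsulfonyl)-3-phenyloxaziridine, O=S(=O)(c1ccccc1)N1OC1c1ccccc1
Why: Kinetic α'-deprotonation at C9 of the α-alkylidene ketone (both esters lack α-hydrogens) and enolate hydroxylation by the N-sulfonyloxaziridine from the face opposite the 1,3-related axial C5 methyl should give the equatorial 9-OH.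

Compound list
1 | 3-ethoxycyclohex-2-en-1-one | CCOC1=CC(=O)CCC1 | starting material
2 | 3-ethoxy-6-methylcyclohex-2-en-1-one (racemic) | CCOC1=CC(=O)C(C)CC1 | intermediate
3 | 5-chloropent-1-yne | C#CCCCCl | starting material
4 | 2-bromo-5-chloropent-1-ene | C=C(Br)CCCCl | intermediate
5 | (6R)-6-(5-chloropent-1-en-2-yl)-3-ethoxy-6-methylcyclohex-2-en-1-one | CCOC1=CC(=O)[C@@](C)(C(=C)CCCCl)CC1 | intermediate
6 | (6R)-3-ethoxy-6-(5-iodopent-1-en-2-yl)-6-methylcyclohex-2-en-1-one | CCOC1=CC(=O)[C@@](C)(C(=C)CCCI)CC1 | intermediate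
7 | (4aR)-7-ethoxy-4a-methyl-4-methylidene-1,2,3,4,4a,5,6,8a-octahydronaphthalen-8a-ol (C8a epimers) | CCOC1=CC2(O)CCCC(=C)[C@@]2(C)CC1 | intermediate (not isolated)
8 | (4aR)-4a-methyl-5-methylidene-4,4a,5,6,7,8-hexahydronaphthalen-2(3H)-one | O=C1CC[C@]2(C)C(=C)CCCC2=C1 | intermediate
9 | (4aR)-4a,5-dimethyl-4,4a,7,8-tetrahydronaphthalen-2(3H)-one | O=C1CC[C@]2(C)C(C)=CCCC2=C1 | intermediate
10 | (4aS,8aS)-4a,5-dimethyl-3,4,4a,7,8,8a-hexahydronaphthalen-2(1H)-one | O=C1CC[C@]2(C)C(C)=CCC[C@H]2C1 | intermediate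
11 | (4a'S,8a'S)-4a',5'-dimethyl-3',4',4a',7',8',8a'-hexahydro-1'H-spiro[1,3-dioxolane-2,2'-naphthalene] | O1CCOC12CC[C@]3(C)C(C)=CCC[C@H]3C2 | intermediate
12 | (4a'S,5'R,6'R,8a'S)-4a',5'-dimethyloctahydro-1'H-spiro[1,3-dioxolane-2,2'-naphthalen]-6'-ol | O[C@@H]1CC[C@H]2CC3(OCCO3)CC[C@]2(C)[C@H]1C | intermediate (not isolated)
13 | (4aS,5R,6R,8aS)-6-hydroxy-4a,5-dimethyloctahydronaphthalen-2(1H)-one | O[C@@H]1CC[C@H]2CC(=O)CC[C@]2(C)[C@H]1C | intermediate
14 | (4aS,5R,6R,8aS)-6-hydroxy-3-(2-hydroxypropan-2-yl)-4a,5-dimethyloctahydronaphthalen-2(1H)-one (C3 epimers) | O[C@@H]1CC[C@H]2CC(=O)C(C(C)(C)O)C[C@]2(C)[C@H]1C | intermediate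
15 | (4aS,5R,6R,8aS)-6-hydroxy-4a,5-dimethyl-3-(propan-2-ylidene)octahydronaphthalen-2(1H)-one | O[C@@H]1CC[C@H]2CC(=O)C(=C(C)C)C[C@]2(C)[C@H]1C | intermediate
16 | 3-methylfuran-2(5H)-one | CC1=CCOC1=O | starting material
17 | angelic acid, (2Z)-2-methylbut-2-enoic acid | C/C=C(/C)C(=O)O | starting material
18 | sodium (2Z)-4-hydroxy-2-methylbut-2-enoate | OC/C=C(/C)C(=O)[O-].[Na+] | intermediate (not isolated)
19 | angelic anhydride, (2Z)-2-methylbut-2-enoic anhydride | C/C=C(/C)C(=O)OC(=O)/C(C)=C\C | intermediate (not isolated)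
20 | (2Z)-2-methyl-4-{[(2Z)-2-methylbut-2-enoyl]oxy}but-2-enoic acid | C/C=C(/C)C(=O)OC/C=C(/C)C(=O)O | intermediate
21 | mixed anhydride of 20 with 2,4,6-trichlorobenzoic acid | C/C=C(/C)C(=O)OC/C=C(/C)C(=O)OC(=O)c1c(Cl)cc(Cl)cc1Cl | intermediate (not isolated)
22 | (1R,2R,4aS,8aS)-1,8a-dimethyl-6-oxo-7-(propan-2-ylidene)decahydronaphthalen-2-yl (2Z)-2-methyl-4-{[(2Z)-2-methylbut-2-enoyl]oxy}but-2-enoate | C/C=C(/C)C(=O)OC/C=C(/C)C(=O)O[C@@H]1CC[C@H]2CC(=O)C(=C(C)C)C[C@]2(C)[C@H]1C | intermediate
23 | (1R,2R,4aR,5S,8aR)-5-hydroxy-1,8a-dimethyl-6-oxo-7-(propan-2-ylidene)decahydronaphthalen-2-yl (2Z)-2-methyl-4-{[(2Z)-2-methylbut-2-enoyl]oxy}but-2-enoate | C/C=C(/C)C(=O)OC/C=C(/C)C(=O)O[C@@H]1CC[C@H]2[C@H](O)C(=O)C(=C(C)C)C[C@]2(C)[C@H]1C | target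

Total step count: 14. Longest linear sequence: 12 steps (steps 1, 3 to 11, 13 and 14, from compound 1).

Steps most likely to fail

Step 3. The chiral catalyst may discriminate the two faces of the tetrasubstituted enolate poorly, or the enolate may equilibrate and couple at the γ-carbon. The fallback replaces asymmetric catalysis by a resolution on a chiral alkoxy group that the key step removes anyway. It sets out from 2: acid-catalysed enol-ether exchange with (1R,2S,5R)-menthol (p-TsOH, toluene, removal of ethanol) should give 6-methyl-3-menthyloxycyclohex-2-en-1-one F1. Enolate alkenylation with 4 as in step 3 but with an achiral catalyst (Pd2(dba)3, P(t-Bu)3) should give the two C6 epimers, the (6R)-alkenylated menthyl enol ether F2 and its (6S) epimer F3, to be separated by chromatography or crystallization. F2 with NaI in acetone should give the (6R)-iodide F4, and t-BuLi followed by aqueous HCl (as in step 5) expels menthol and rejoins the route at 8.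

Step 5. The new alkyllithium may be quenched by proton transfer from the γ-methylene (C7) of the vinylogous ester, or t-BuLi may attack the carbonyl before the exchange. The fallback makes the same C1–C10 bond by a radical conjugate addition after the carbonyl has been transposed. It sets out from 5: i-Bu2AlH (toluene, −78 °C) then 1 M HCl should give (4S)-4-(5-chloropent-1-en-2-yl)-4-methylcyclohex-2-en-1-one F5. NaI in acetone should give (4S)-4-(5-iodopent-1-en-2-yl)-4-methylcyclohex-2-en-1-one F6. Bu3SnH and AIBN (benzene, 80 °C) should close ring A by 6-exo-trig addition of the C1 radical to C10 and give cis-fused (4aS,8aR)-4a-methyl-5-methylideneoctahydronaphthalen-2(1H)-one F7. Dehydrogenation with IBX (DMSO–toluene, 70 °C) toward the ring fusion removes the C10 centre and rejoins the route at 8.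

Step 14. The amide base may deprotonate the γ-positions of the dienoate side chain or trigger acyl transfer instead of clean C9 enolization. The fallback hydroxylates before the ester is attached and uses two silyl ethers of graded lability. It sets out from 15: Et3SiCl and imidazole should give the 6-triethylsilyl ether of 15 F8. KN(SiMe3)2 and the oxaziridine of step 14 should give the 1-hydroxy ketone of F8 F9. t-BuMe2SiOTf and 2,6-lutidine should give the 1-tert-butyldimethylsilyl 6-triethylsilyl bis-ether F10. PPTS in MeOH at 0 °C should remove only the triethylsilyl group and give the 6-hydroxy 1-silyl ether F11. Yamaguchi esterification with 20 as in step 13 should give the 9-O-silylated target F12 (9-O in eremophilane numbering, the 5-silyloxy group of the decahydronaphthalen-2-yl ester), and HF·pyridine in THF rejoins the route at 23.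

Further compounds
F1 | step 3 | (6RS)-6-methyl-3-{[(1R,2S,5R)-5-methyl-2-(propan-2-yl)cyclohexyl]oxy}cyclohex-2-en-1-one | CC(C)[C@@H]1CC[C@@H](C)C[C@H]1OC1=CC(=O)C(C)CC1
F2 | step 3 | (6R)-6-(5-chloropent-1-en-2-yl)-6-methyl-3-{[(1R,2S,5R)-5-methyl-2-(propan-2-yl)cyclohexyl]oxy}cyclohex-2-en-1-one | CC(C)[C@@H]1CC[C@@H](C)C[C@H]1OC1=CC(=O)[C@@](C)(C(=C)CCCCl)CC1
F3 | step 3 | (6S)-6-(5-chloropent-1-en-2-yl)-6-methyl-3-{[(1R,2S,5R)-5-methyl-2-(propan-2-yl)cyclohexyl]oxy}cyclohex-2-en-1-one | CC(C)[C@@H]1CC[C@@H](C)C[C@H]1OC1=CC(=O)[C@](C)(C(=C)CCCCl)CC1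
F4 | step 3 | (6R)-6-(5-iodopent-1-en-2-yl)-6-methyl-3-{[(1R,2S,5R)-5-methyl-2-(propan-2-yl)cyclohexyl]oxy}cyclohex-2-en-1-one | CC(C)[C@@H]1CC[C@@H](C)C[C@H]1OC1=CC(=O)[C@@](C)(C(=C)CCCI)CC1
F5 | step 5 | (4S)-4-(5-chloropent-1-en-2-yl)-4-methylcyclohex-2-en-1-one | O=C1CC[C@](C)(C(=C)CCCCl)C=C1
F6 | step 5 | (4S)-4-(5-iodopent-1-en-2-yl)-4-methylcyclohex-2-en-1-one | O=C1CC[C@](C)(C(=C)CCCI)C=C1
F7 | step 5 | (4aS,8aR)-4a-methyl-5-methylideneoctahydronaphthalen-2(1H)-one | O=C1CC[C@]2(C)C(=C)CCC[C@@H]2C1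
F8 | step 14 | (4aS,5R,6R,8aS)-4a,5-dimethyl-3-(propan-2-ylidene)-6-[(triethylsilyl)oxy]octahydronaphthalen-2(1H)-one | CC[Si](CC)(CC)O[C@@H]1CC[C@H]2CC(=O)C(=C(C)C)C[C@]2(C)[C@H]1C
F9 | step 14 | (1S,4aR,5R,6R,8aR)-1-hydroxy-4a,5-dimethyl-3-(propan-2-ylidene)-6-[(triethylsilyl)oxy]octahydronaphthalen-2(1H)-one | CC[Si](CC)(CC)O[C@@H]1CC[C@H]2[C@H](O)C(=O)C(=C(C)C)C[C@]2(C)[C@H]1C
F10 | step 14 | (1S,4aR,5R,6R,8aR)-1-[(tert-butyldimethylsilyl)oxy]-4a,5-dimethyl-3-(propan-2-ylidene)-6-[(triethylsilyl)oxy]octahydronaphthalen-2(1H)-one | CC[Si](CC)(CC)O[C@@H]1CC[C@H]2[C@H](O[Si](C)(C)C(C)(C)C)C(=O)C(=C(C)C)C[C@]2(C)[C@H]1C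
F11 | step 14 | (1S,4aR,5R,6R,8aR)-1-[(tert-butyldimethylsilyl)oxy]-6-hydroxy-4a,5-dimethyl-3-(propan-2-ylidene)octahydronaphthalen-2(1H)-one | O[C@@H]1CC[C@H]2[C@H](O[Si](C)(C)C(C)(C)C)C(=O)C(=C(C)C)C[C@]2(C)[C@H]1C
F12 | step 14 | (1R,2R,4aR,5S,8aR)-5-[(tert-butyldimethylsilyl)oxy]-1,8a-dimethyl-6-oxo-7-(propan-2-ylidene)decahydronaphthalen-2-yl (2Z)-2-methyl-4-{[(2Z)-2-methylbut-2-enoyl]oxy}but-2-enoate | C/C=C(/C)C(=O)OC/C=C(/C)C(=O)O[C@@H]1CC[C@H]2[C@H](O[Si](C)(C)C(C)(C)C)C(=O)C(=C(C)C)C[C@]2(C)[C@H]1C
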